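**Retrosynthetic overview** (lignan numbering: C7/C8/C9 on the 3,4-dihydroxy-5-methoxyphenyl side, C7'/C8'/C9' on the 4-hydroxy-3,5-dimethoxyphenyl side)
1. Sauriol B (18) ⇐ tris-MOM ether 17 ⇐ diol 15, with both C-methyls (C9, C9') carried as CH2OH ⇐ lactone acetal 14 ⇐ dithiane adduct 13.
2. Key disconnections in 13, made in one operation on butenolide 10: C8'–C7' (lactone enolate + benzylic bromide 7) and C7–C8 (1,4-addition of lithiated dithiane 11, i.e. C7 with reversed polarity).
3. Enabling feature: the chain C9–C8–C8'–C9' (two adjacent methines, each bearing a methyl) maps onto a γ-butyrolactone, O–C9'(=O)–C8'–C8–C9(O-menthyl). In that ring C8' is an enolate carbon, C8 a Michael-acceptor carbon, and the C9 acetal relays its configuration to C8 and then to C8'. The CH2 (C7') on the 4-hydroxy-3,5-dimethoxyphenyl ring serves as the benzylic electrophile.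
4. Rings: both benzene rings are bought (aldehydes 1 and 4) and no ring of the target is formed. The only ring handled is the temporary furanone from 8, opened reductively in step 9.

Key step: step 7

Assumption: 5-hydroxyfuran-2(5H)-one (8) is taken as a purchasable compound (it is the dye-sensitised photo-oxygenation product of furfural).

**Route**

Step 1
Reactants: 1 3,4-dihydroxy-5-methoxybenzaldehyde (5-hydroxyvanillin)
Product: 2 2-(3,4-dihydroxy-5-methoxyphenyl)-1,3-dithiane
Conditions: HS(CH2)3SH, BF3·OEt2 (cat.), CH2Cl2/AcOH, 0 °C → rt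
Reagents that add atoms: propane-1,3-dithiol, SCCCS
Why: Lewis-acid-catalysed dithioacetalisation of an aryl aldehyde, which tolerates free phenols and turns the future C7 into a carbon that can be deprotonated (polarity reversal).

Step 2
Reactants: 2 2-(3,4-dihydroxy-5-methoxyphenyl)-1,3-dithiane
Product: 3 2-[3-methoxy-4,5-bis(methoxymethoxy)phenyl]-1,3-dithiane
Conditions: MOMCl, iPr2NEt, CH2Cl2, 0 °C → rt
Reagents that add atoms: chloromethyl methyl ether (MOMCl), COCCl
Why: Base-mediated O-alkylation of both phenols with MOMCl (Williamson-type), placed after step 1 because MOM ethers would not survive the Lewis acid and dithiol, whereas they should withstand n-BuLi, Raney nickel and hydride later on.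

Step 3
Reactants: 4 4-hydroxy-3,5-dimethoxybenzaldehyde (syringaldehyde)
Product: 5 3,5-dimethoxy-4-(methoxymethoxy)benzaldehyde
Conditions: MOMCl, iPr2NEt, CH2Cl2, 0 °C → rt
Reagents that add atoms: chloromethyl methyl ether (MOMCl), COCCl
Why: The same Williamson-type MOM protection, applied to the hindered but acidic syringyl phenol.

Step 4
Reactants: 5 3,5-dimethoxy-4-(methoxymethoxy)benzaldehyde
Product: 6 [3,5-dimethoxy-4-(methoxymethoxy)phenyl]methanol
Conditions: NaBH4, MeOH, 0 °C
Reagents that add atoms: none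
Why: Sodium borohydride reduction of an aryl aldehyde to the benzylic alcohol, with the MOM and methyl ethers inert.

Step 5
Reactants: 6 [3,5-dimethoxy-4-(methoxymethoxy)phenyl]methanol
Product: 7 5-(bromomethyl)-1,3-dimethoxy-2-(methoxymethoxy)benzene
Conditions: CBr4, PPh3, CH2Cl2, 0 °C; short silica plug, used at once
Reagents that add atoms: carbon tetrabromide, BrC(Br)(Br)Br
Why: Appel bromination under neutral conditions should spare the MOM acetal, and the bromide is used immediately because an electron-rich benzylic bromide ionises easily.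

Step 6
Reactants: 8 5-hydroxyfuran-2(5H)-one; 9 (−)-menthol, (1R,2S,5R)-2-isopropyl-5-methylcyclohexan-1-ol
Product: 10 (5R)-5-{[(1R,2S,5R)-2-isopropyl-5-methylcyclohexyl]oxy}furan-2(5H)-one
Conditions: CSA (cat.), toluene, reflux (Dean–Stark); crystallisation from petroleum ether, mother liquor re-equilibrated with CSA and recrystallised
Reagents that add atoms: none
Why: Acid-catalysed acetalisation of the cyclic hemiacetal with menthol should give both C5 epimers, which interconvert under acid through the oxocarbenium ion, so that crystallisation of the (5R) epimer with recycling of the mother liquor (crystallisation-induced diastereomer transformation) sets the acetal stereocentre.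

Step 7
Reactants: 3 2-[3-methoxy-4,5-bis(methoxymethoxy)phenyl]-1,3-dithiane; 10 (5R)-5-(menthyloxy)furan-2(5H)-one; 7 5-(bromomethyl)-1,3-dimethoxy-2-(methoxymethoxy)benzene
Product: 13 (3R,4R,5R)-3-[3,5-dimethoxy-4-(methoxymethoxy)benzyl]-4-{2-[3-methoxy-4,5-bis(methoxymethoxy)phenyl]-1,3-dithian-2-yl}-5-{[(1R,2S,5R)-2-isopropyl-5-methylcyclohexyl]oxy}dihydrofuran-2(3H)-one, via 2-lithio-1,3-dithiane 11 (not isolated), via lactone lithium enolate 12 (not isolated)
Conditions: n-BuLi, THF, −78 → −20 °C; 10, −78 °C; then 7, DMPU, −78 °C → rt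
Reagents that add atoms: none
Why: n-BuLi deprotonates 3 at the dithiane C2 to give 11, an acyl-anion equivalent of C7, which adds 1,4 to butenolide 10 to give lithium enolate 12; 12 is then C-benzylated at C3 (lignan C8') by bromide 7 in an SN2 step, which forms the C8'–C7' bond. The closest known reaction type is the one-pot conjugate addition–enolate alkylation of 2-aryl-2-lithio-1,3-dithianes with butenolides and benzylic bromides, including 5-alkoxy-2(5H)-furanones as chiral acceptors. No ring is closed: the lactone ring is already present and acts only as a template. C4 (lignan C8) is set by the C5 menthyloxy group, the nucleophile adding to the face of the planar butenolide anti to it, and C3 (lignan C8') is set by the new C4 substituent, the bromide approaching the enolate face trans to the bulky dithianyl group. The step needs 1,4- over 1,2-addition, secured by the soft sulfur- and aryl-stabilised anion in THF at −78 °C, and C-mono-alkylation over O- or dialkylation, secured by the reactive benzylic bromide with DMPU and by the quaternary dithiane carbon that shields the remaining α-hydrogen.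

Step 8
Reactants: 13 dithiane adduct
Product: 14 (3R,4R,5R)-3-[3,5-dimethoxy-4-(methoxymethoxy)benzyl]-4-[3-methoxy-4,5-bis(methoxymethoxy)benzyl]-5-{[(1R,2S,5R)-2-isopropyl-5-methylcyclohexyl]oxy}dihydrofuran-2(3H)-one
Conditions: Raney Ni (W-2, washed neutral), EtOH/THF, reflux
Reagents that add atoms: none
Why: Raney-nickel hydrogenolysis of the two benzylic C–S bonds (Mozingo-type desulfurisation) turns the dithiane carbon into the C7 methylene without touching the MOM ethers, the acyl acetal or the two stereocentres, and it is placed before any sulfonate is made so that sulfur cannot act as a neighbouring group.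

Step 9
Reactants: 14 lactone acetal
Product: 15 (2R,3R)-2-[3-methoxy-4,5-bis(methoxymethoxy)benzyl]-3-[3,5-dimethoxy-4-(methoxymethoxy)benzyl]butane-1,4-diol
Conditions: LiAlH4, THF, 0 °C → reflux; aqueous NaOH work-up
Reagents that add atoms: none
Why: LiAlH4 reduction of the acyloxy acetal (a masked aldehyde-acid) should open the ring, expel menthoxide and reduce both carbons (C9' and C9) to CH2OH, leaving C8 and C8' untouched because the aldehyde is reduced as soon as it is unmasked.

Step 10
Reactants: 15 diol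
Product: 16 (2R,3R)-2-[3-methoxy-4,5-bis(methoxymethoxy)benzyl]-3-[3,5-dimethoxy-4-(methoxymethoxy)benzyl]butane-1,4-diyl dimethanesulfonate
Conditions: MsCl, Et3N, CH2Cl2, −20 → 0 °C
Reagents that add atoms: methanesulfonyl chloride, CS(=O)(=O)Cl
Why: Sulfonylation through sulfene (MsCl/Et3N) is fast at low temperature, so both primary alcohols should be mesylated before the mono-mesylate can close to a tetrahydrofuran.

Step 11
Reactants: 16 dimesylate
Product: 17 (2R,3R)-1-[3-methoxy-4,5-bis(methoxymethoxy)phenyl]-4-[3,5-dimethoxy-4-(methoxymethoxy)phenyl]-2,3-dimethylbutane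
Conditions: LiEt3BH, THF, 0 °C → reflux
Reagents that add atoms: none
Why: SN2 displacement of the two primary mesylates by the strongly nucleophilic hydride of LiEt3BH should convert both CH2OMs groups into the C9 and C9' methyl groups without touching the adjacent stereocentres.

Step 12
Reactants: 17 tris-MOM ether
Product: 18 sauriol B, 5-[(2R,3R)-4-(4-hydroxy-3,5-dimethoxyphenyl)-2,3-dimethylbutyl]-3-methoxybenzene-1,2-diol
Conditions: HCl (cat.), degassed MeOH, 50 °C, Ar
Reagents that add atoms: none
Why: Acid-catalysed transacetalisation of the three MOM ethers in methanol should release the three phenols, the formaldehyde unit being trapped as dimethoxymethane, while the aryl methyl ethers stay.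

**Compound list**
1 | 3,4-dihydroxy-5-methoxybenzaldehyde (5-hydroxyvanillin) | COc1cc(C=O)cc(O)c1O | starting material
2 | 2-(3,4-dihydroxy-5-methoxyphenyl)-1,3-dithiane | COc1cc(C2SCCCS2)cc(O)c1O | intermediate
3 | 2-[3-methoxy-4,5-bis(methoxymethoxy)phenyl]-1,3-dithiane | COCOc1cc(C2SCCCS2)cc(OC)c1OCOC | intermediate
4 | 4-hydroxy-3,5-dimethoxybenzaldehyde (syringaldehyde) | COc1cc(C=O)cc(OC)c1O | starting material
5 | 3,5-dimethoxy-4-(methoxymethoxy)benzaldehyde | COCOc1c(OC)cc(C=O)cc1OC | intermediate
6 | [3,5-dimethoxy-4-(methoxymethoxy)phenyl]methanol | COCOc1c(OC)cc(CO)cc1OC | intermediate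
7 | 5-(bromomethyl)-1,3-dimethoxy-2-(methoxymethoxy)benzene | COCOc1c(OC)cc(CBr)cc1OC | intermediate
8 | 5-hydroxyfuran-2(5H)-one (racemic cyclic hemiacetal) | O=C1C=CC(O)O1 | starting material
9 | (−)-menthol, (1R,2S,5R)-2-isopropyl-5-methylcyclohexan-1-ol | CC(C)[C@@H]1CC[C@@H](C)C[C@H]1O | starting material
10 | (5R)-5-{[(1R,2S,5R)-2-isopropyl-5-methylcyclohexyl]oxy}furan-2(5H)-one | O=C1C=C[C@H](O[C@@H]2C[C@H](C)CC[C@H]2C(C)C)O1 | intermediate
11 | 2-lithio-2-[3-methoxy-4,5-bis(methoxymethoxy)phenyl]-1,3-dithiane (not isolated) | [Li]C1(SCCCS1)c2cc(OC)c(OCOC)c(OCOC)c2 | intermediate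
12 | lithium enolate of (4R,5R)-4-{2-[3-methoxy-4,5-bis(methoxymethoxy)phenyl]-1,3-dithian-2-yl}-5-(menthyloxy)dihydrofuran-2(3H)-one (not isolated) | [Li]OC1=C[C@@H](C2(SCCCS2)c3cc(OC)c(OCOC)c(OCOC)c3)[C@H](O[C@@H]4C[C@H](C)CC[C@H]4C(C)C)O1 | intermediate
13 | (3R,4R,5R)-3-[3,5-dimethoxy-4-(methoxymethoxy)benzyl]-4-{2-[3-methoxy-4,5-bis(methoxymethoxy)phenyl]-1,3-dithian-2-yl}-5-(menthyloxy)dihydrofuran-2(3H)-one | COc1cc(cc(OCOC)c1OCOC)C2(SCCCS2)[C@@H]([C@H](O[C@@H]3C[C@H](C)CC[C@H]3C(C)C)OC4=O)[C@H]4Cc5cc(OC)c(OCOC)c(OC)c5 | intermediate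
14 | (3R,4R,5R)-3-[3,5-dimethoxy-4-(methoxymethoxy)benzyl]-4-[3-methoxy-4,5-bis(methoxymethoxy)benzyl]-5-(menthyloxy)dihydrofuran-2(3H)-one | COc1cc(cc(OCOC)c1OCOC)C[C@@H]([C@H](O[C@@H]2C[C@H](C)CC[C@H]2C(C)C)OC3=O)[C@H]3Cc4cc(OC)c(OCOC)c(OC)c4 | intermediate
15 | (2R,3R)-2-[3-methoxy-4,5-bis(methoxymethoxy)benzyl]-3-[3,5-dimethoxy-4-(methoxymethoxy)benzyl]butane-1,4-diol | COc1cc(cc(OCOC)c1OCOC)C[C@@H](CO)[C@H](CO)Cc2cc(OC)c(OCOC)c(OC)c2 | intermediate
16 | (2R,3R)-2-[3-methoxy-4,5-bis(methoxymethoxy)benzyl]-3-[3,5-dimethoxy-4-(methoxymethoxy)benzyl]butane-1,4-diyl dimethanesulfonate | COc1cc(cc(OCOC)c1OCOC)C[C@@H](COS(C)(=O)=O)[C@H](COS(C)(=O)=O)Cc2cc(OC)c(OCOC)c(OC)c2 | intermediate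
17 | (2R,3R)-1-[3-methoxy-4,5-bis(methoxymethoxy)phenyl]-4-[3,5-dimethoxy-4-(methoxymethoxy)phenyl]-2,3-dimethylbutane | COc1cc(cc(OCOC)c1OCOC)C[C@@H](C)[C@H](C)Cc2cc(OC)c(OCOC)c(OC)c2 | intermediate
18 | sauriol B, 5-[(2R,3R)-4-(4-hydroxy-3,5-dimethoxyphenyl)-2,3-dimethylbutyl]-3-methoxybenzene-1,2-diol | COc1cc(C[C@@H](C)[C@H](C)Cc2cc(OC)c(O)c(OC)c2)cc(O)c1O | target

**Totals**
Total step count: 12.
Longest linear sequence: 9 steps (4 → 5 → 6 → 7 → 13 → 14 → 15 → 16 → 17 → 18; steps 3, 4, 5, 7, 8, 9, 10, 11, 12).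

**Steps most likely to fail**

Step 7. The risks are competing 1,2-addition of the dithiane anion to the lactone carbonyl, and slow C-benzylation of the hindered enolate, so that the protonated Michael adduct is recovered or O-alkylation and dialkylation intervene. The fallback sets out from 3 and 10 and separates the two bond formations. The conjugate addition is run alone (n-BuLi, THF, −78 °C, then 10) and quenched with NH4Cl to give the Michael adduct (4R,5R)-4-{2-[3-methoxy-4,5-bis(methoxymethoxy)phenyl]-1,3-dithian-2-yl}-5-(menthyloxy)dihydrofuran-2(3H)-one F1. Raney nickel in ethanol then gives the unhindered β-benzyl lactone (4R,5R)-4-[3-methoxy-4,5-bis(methoxymethoxy)benzyl]-5-(menthyloxy)dihydrofuran-2(3H)-one F2. Its lithium enolate (LDA, THF, −78 °C) is benzylated with 7 trans to the C4 benzyl group, the classical trans-alkylation of β-substituted butyrolactones, and the route is rejoined at 14.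

Step 10. The risk is ring closure of the mono-mesylate by the remaining hydroxyl to a 3,4-dibenzyltetrahydrofuran before the second mesylation. The fallback sets out from 15 and avoids sulfonates and hydride altogether. Both hydroxyls are activated as alkoxyphosphonium ions in the presence of excess iodide (PPh3, I2, imidazole, toluene/MeCN) to give the diiodide (2R,3R)-1,4-diiodo-2-[3-methoxy-4,5-bis(methoxymethoxy)benzyl]-3-[3,5-dimethoxy-4-(methoxymethoxy)benzyl]butane F3. Radical deiodination (Bu3SnH, AIBN, toluene, 80 °C) then gives the two methyl groups, and the route is rejoined at 17.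

Step 11. The risks are hydride attack at sulfur instead of carbon, which frees an alkoxide that closes onto the neighbouring mesylate, and slow displacement at the β-branched primary carbons. The fallback sets out from 16 and replaces hydride by a soft, non-basic sulfur nucleophile. Sodium thiophenolate (PhSH, NaH, DMF, rt) should give the bis-sulfide (2R,3R)-1,4-bis(phenylsulfanyl)-2-[3-methoxy-4,5-bis(methoxymethoxy)benzyl]-3-[3,5-dimethoxy-4-(methoxymethoxy)benzyl]butane F4. Raney-nickel hydrogenolysis of the C–S bonds (EtOH, reflux) then gives the methyl groups, and the route is rejoined at 17.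

**Further compounds**
F1 | step 7 | (4R,5R)-4-{2-[3-methoxy-4,5-bis(methoxymethoxy)phenyl]-1,3-dithian-2-yl}-5-(menthyloxy)dihydrofuran-2(3H)-one | O=C1C[C@@H](C2(SCCCS2)c3cc(OC)c(OCOC)c(OCOC)c3)[C@H](O[C@@H]4C[C@H](C)CC[C@H]4C(C)C)O1
F2 | step 7 | (4R,5R)-4-[3-methoxy-4,5-bis(methoxymethoxy)benzyl]-5-(menthyloxy)dihydrofuran-2(3H)-one | O=C1C[C@@H](Cc2cc(OC)c(OCOC)c(OCOC)c2)[C@H](O[C@@H]3C[C@H](C)CC[C@H]3C(C)C)O1
F3 | step 10 | (2R,3R)-1,4-diiodo-2-[3-methoxy-4,5-bis(methoxymethoxy)benzyl]-3-[3,5-dimethoxy-4-(methoxymethoxy)benzyl]butane | COc1cc(cc(OCOC)c1OCOC)C[C@@H](CI)[C@H](CI)Cc2cc(OC)c(OCOC)c(OC)c2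
F4 | step 11 | (2R,3R)-1,4-bis(phenylsulfanyl)-2-[3-methoxy-4,5-bis(methoxymethoxy)benzyl]-3-[3,5-dimethoxy-4-(methoxymethoxy)benzyl]butane | COc1cc(cc(OCOC)c1OCOC)C[C@@H](CSc2ccccc2)[C@H](CSc3ccccc3)Cc4cc(OC)c(OCOC)c(OC)c4
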